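Everything rests on opening the pyrazine ring of the imidazo[1,2-a]pyrazin-3(7H)-one at N7=C8 and N4–C5. C5, the only unsubstituted carbon of that ring, enters as the terminal CH2 of an N-vinylic phosphazene (C5=C6–N7), and the ring-fusion nitrogen N4 as the methoxy-bearing nitrogen of an α-keto amidoxime ether (C8 ketone, C8a, N4) whose amino nitrogen already carries the protected tyrosine unit. One operation, aza-Wittig condensation followed by 6π-azaelectrocyclization of the 1,4-diazatriene and loss of methanol, should deliver the fully substituted aminopyrazine at the aromatic oxidation level without an oxidant. Acidolysis and cyclodehydration of N4 onto the tyrosine carboxyl then close the imidazolone.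

Key step: step 8

Remarks on the chemistry (assumptions):
- The target SMILES is that of coelenterazine. Atom labels (N4, C5, C8a and so on) follow the imidazo[1,2-a]pyrazin-3(7H)-one numbering of the target.
- The target has no stereocentre, because the tyrosine α-carbon becomes trigonal C2 in the last step. L-configured material is used only because it is the commercial form, and loss of configuration at any stage is without consequence.
- Both phenols are carried as tert-butyl ethers and the carboxyl as its tert-butyl ester. Both building blocks (5 and 10) are commercial in this form. These groups survive KOtBu, azide, carbonate and heat. The bulky ester keeps the oximate of 8 and the oxime nitrogen of 9 from closing onto the carboxyl. All three groups fall in one acid step.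
- The C=N geometry of amidoximes 8 and 9 is mobile through the N–H tautomer, so their SMILES are written without it.

Step 1
Reactants: 1 phenylacetyl chloride
Product: 2 1-diazo-3-phenylpropan-2-one
Conditions: TMSCHN2 (2 equiv), THF/MeCN 1:1, 0 °C to rt
Reagents that add atoms: trimethylsilyldiazomethane, C[Si](C)(C)C=[N+]=[N-]
Why: Acylation of the diazoalkane carbon by the acid chloride with loss of the silyl group (Arndt–Eistert-type diazoketone synthesis) should give the diazomethyl ketone, the excess reagent scavenging acid so that neither the chloromethyl ketone nor phenylketene takes over.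

Step 2
Reactants: 2 1-diazo-3-phenylpropan-2-one
Product: 4 (Z)-N-hydroxy-2-oxo-3-phenylpropanimidoyl chloride, via 1-chloro-1-nitroso-3-phenylpropan-2-one 3 (not isolated)
Conditions: NOCl (1.1 equiv), CH2Cl2, −20 to 0 °C
Reagents that add atoms: nitrosyl chloride, O=NCl
Why: Electrophilic nitrosation of the diazo carbon with loss of N2 and capture by chloride gives the C-nitroso compound 3, which tautomerizes to the oxime; this reaction of diazocarbonyl compounds with nitrosyl chloride is an established entry to α-oxo hydroximoyl chlorides.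

Step 3
Reactants: 4 (Z)-N-hydroxy-2-oxo-3-phenylpropanimidoyl chloride; 5 O-tert-butyl-L-tyrosine tert-butyl ester hydrochloride
Product: 8 tert-butyl O-tert-butyl-N-[1-(hydroxyimino)-2-oxo-3-phenylpropyl]-L-tyrosinate, via tert-butyl O-tert-butyl-L-tyrosinate 6 (not isolated), via 2-oxo-3-phenylpropanenitrile oxide 7 (not isolated)
Conditions: Et3N (2.1 equiv, added slowly), CH2Cl2, −20 to 0 °C
Reagents that add atoms: none
Why: Triethylamine frees amine 6 and dehydrochlorinates 4 to the acyl nitrile oxide 7, to which the primary amine adds (1,3-addition of an amine to a nitrile oxide, the standard amidoxime synthesis) faster than the dipole dimerizes when the base is added slowly; the α-stereocentre is not touched.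

Step 4
Reactants: 8 tert-butyl O-tert-butyl-N-[1-(hydroxyimino)-2-oxo-3-phenylpropyl]-L-tyrosinate
Product: 9 tert-butyl O-tert-butyl-N-[1-(methoxyimino)-2-oxo-3-phenylpropyl]-L-tyrosinate
Conditions: Me2SO4 (1.1 equiv), K2CO3, acetone, 0 °C to rt
Reagents that add atoms: dimethyl sulfate, COS(=O)(=O)OC
Why: The oxime OH, acidified by the adjacent ketone, is the only site that K2CO3 deprotonates, and the hard electrophile alkylates the oximate on oxygen (Williamson-type O-alkylation of an α-oxo oxime), while the tert-butyl ester resists attack by the oximate.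

Step 5
Reactants: 10 4-tert-butoxystyrene
Product: 11 1-(1-azido-2-iodoethyl)-4-tert-butoxybenzene (racemic)
Conditions: NaN3, ICl, MeCN, −20 °C; then 10, −20 °C to rt
Reagents that add atoms: iodine monochloride, ClI; sodium azide, [Na+].[N-]=[N+]=[N-]
Why: Iodine azide formed in the flask adds across the alkene by way of an iodonium ion that azide opens at the benzylic carbon (Markovnikov iodoazidation), giving the racemic adduct, whose stereocentre is removed in the next step.

Step 6
Reactants: 11 1-(1-azido-2-iodoethyl)-4-tert-butoxybenzene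
Product: 12 1-(1-azidoethenyl)-4-tert-butoxybenzene
Conditions: KOtBu, Et2O, 0 °C
Reagents that add atoms: none
Why: E2 dehydroiodination with the bulky base removes the benzylic hydrogen α to the azide and should give the α-azidostyrene (vinyl azide synthesis by elimination), to which the aryl tert-butyl ether is inert.

Step 7
Reactants: 12 1-(1-azidoethenyl)-4-tert-butoxybenzene
Product: 14 N-[1-(4-tert-butoxyphenyl)ethenyl]iminotriphenylphosphorane, via phosphazide 13 (not isolated)
Conditions: PPh3 (1.0 equiv), Et2O, 0 °C to rt, Ar
Reagents that add atoms: triphenylphosphine, c1ccc(cc1)P(c1ccccc1)c1ccccc1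
Why: Staudinger reaction: the phosphine adds to the terminal azide nitrogen, the phosphazide 13 loses N2, and the conjugated N-vinylic phosphazene should be obtained under anhydrous conditions and used without chromatography.

Step 8
Reactants: 14 N-[1-(4-tert-butoxyphenyl)ethenyl]iminotriphenylphosphorane; 9 tert-butyl O-tert-butyl-N-[1-(methoxyimino)-2-oxo-3-phenylpropyl]-L-tyrosinate
Product: 17 tert-butyl N-[3-benzyl-5-(4-tert-butoxyphenyl)pyrazin-2-yl]-O-tert-butyl-L-tyrosinate, via 1-methoxy-1,4-diazatriene 15 (not isolated), via 1-methoxy-1,6-dihydropyrazine 16 (not isolated)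
Conditions: toluene, 4 Å molecular sieves, Ar, 60 °C; then 130 °C (sealed tube)
Reagents that add atoms: none
Why: Proposed new method: the phosphazene nitrogen of 14 adds to the ketone of 9, which the adjacent methoxyimino carbon activates, and the oxazaphosphetidine collapses to Ph3PO and the N-vinyl ketimine 15, a 1-methoxy-1,4-diazatriene N4=C8a–C8=N7–C6=C5. On heating, a thermal disrotatory 6π-azaelectrocyclization joins N4 to the terminal methylene C5 and closes the six-membered ring as the 1-methoxy-1,6-dihydropyrazine 16, which aromatizes by elimination of methanol across N4–C5, so the N–O bond supplies the oxidation level. The closest known reaction types are the aza-Wittig reaction of N-vinylic phosphazenes with activated carbonyl compounds to give 2-azadienes and the thermal ring closure of O-alkylated 1-hydroxy-1,4-diazatrienes to pyrazines with loss of alcohol. No stereocentre is created, and the tyrosine α-carbon is a spectator whose configuration does not matter for the target. The step needs attack at the ketone and not at the ester, which the bulk of the tert-butyl ester and the α-imino activation should secure, and it needs the methoxy group turned away from C8, which the Z-amidoxime has and which N–H tautomerism of the amidoxime and inversion at the imine nitrogen can restore. The regiochemistry (benzyl on C8, aryl on C6, hydrogen on C5) is fixed by the connectivity of the two partners and cannot scramble.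

Step 9
Reactants: 17 tert-butyl N-[3-benzyl-5-(4-tert-butoxyphenyl)pyrazin-2-yl]-O-tert-butyl-L-tyrosinate
Product: 18 N-[3-benzyl-5-(4-hydroxyphenyl)pyrazin-2-yl]-L-tyrosine
Conditions: TFA/H2O 95:5, rt; then pH 4–5
Reagents that add atoms: none
Why: Acidolysis by loss of tert-butyl cation (E1) should cleave the tert-butyl ester and both aryl tert-butyl ethers in one operation, water trapping the cation, while the aminopyrazine is only protonated.

Step 10
Reactants: 18 N-[3-benzyl-5-(4-hydroxyphenyl)pyrazin-2-yl]-L-tyrosine
Product: 20 coelenterazine, via 2H-imidazopyrazinone tautomer 19 (not isolated)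
Conditions: DCC (1.1 equiv), pyridine, rt, Ar, degassed
Reagents that add atoms: none
Why: Carbodiimide activation of the carboxylic acid lets the pyrazine ring nitrogen next to the amino group (N4 of the target) acylate intramolecularly (5-exo-trig cyclodehydration, the classical closure of N-(pyrazin-2-yl) α-amino acids), and the 2H-tautomer 19 shifts its C2 hydrogen to N7 to give the conjugated 3,7-dihydro form, so the former stereocentre becomes trigonal.

Compound list
1 | phenylacetyl chloride | O=C(Cl)Cc1ccccc1 | starting material
2 | 1-diazo-3-phenylpropan-2-one | [N-]=[N+]=CC(=O)Cc1ccccc1 | intermediate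
3 | 1-chloro-1-nitroso-3-phenylpropan-2-one (racemic, formed in the flask) | O=NC(Cl)C(=O)Cc1ccccc1 | intermediate
4 | (Z)-N-hydroxy-2-oxo-3-phenylpropanimidoyl chloride | O/N=C(\Cl)C(=O)Cc1ccccc1 | intermediate
5 | O-tert-butyl-L-tyrosine tert-butyl ester hydrochloride | Cl.CC(C)(C)OC(=O)[C@@H](N)Cc1ccc(OC(C)(C)C)cc1 | starting material
6 | tert-butyl O-tert-butyl-L-tyrosinate (free amine, formed in the flask) | CC(C)(C)OC(=O)[C@@H](N)Cc1ccc(OC(C)(C)C)cc1 | intermediate
7 | 2-oxo-3-phenylpropanenitrile oxide (formed in the flask) | [O-][N+]#CC(=O)Cc1ccccc1 | intermediate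
8 | tert-butyl O-tert-butyl-N-[1-(hydroxyimino)-2-oxo-3-phenylpropyl]-L-tyrosinate | CC(C)(C)OC(=O)[C@H](Cc1ccc(OC(C)(C)C)cc1)NC(=NO)C(=O)Cc1ccccc1 | intermediate
9 | tert-butyl O-tert-butyl-N-[1-(methoxyimino)-2-oxo-3-phenylpropyl]-L-tyrosinate | CC(C)(C)OC(=O)[C@H](Cc1ccc(OC(C)(C)C)cc1)NC(=NOC)C(=O)Cc1ccccc1 | intermediate
10 | 4-tert-butoxystyrene | C=Cc1ccc(OC(C)(C)C)cc1 | starting material
11 | 1-(1-azido-2-iodoethyl)-4-tert-butoxybenzene (racemic) | [N-]=[N+]=NC(CI)c1ccc(OC(C)(C)C)cc1 | intermediate
12 | 1-(1-azidoethenyl)-4-tert-butoxybenzene | C=C(N=[N+]=[N-])c1ccc(OC(C)(C)C)cc1 | intermediate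
13 | 1-[1-(4-tert-butoxyphenyl)ethenyl]-3-(triphenyl-λ5-phosphanylidene)triazene (phosphazide, formed in the flask) | C=C(N=NN=P(c1ccccc1)(c1ccccc1)c1ccccc1)c1ccc(OC(C)(C)C)cc1 | intermediate
14 | N-[1-(4-tert-butoxyphenyl)ethenyl]iminotriphenylphosphorane | C=C(N=P(c1ccccc1)(c1ccccc1)c1ccccc1)c1ccc(OC(C)(C)C)cc1 | intermediate
15 | tert-butyl O-tert-butyl-N-[2-{[1-(4-tert-butoxyphenyl)ethenyl]imino}-1-(methoxyimino)-3-phenylpropyl]-L-tyrosinate (1-methoxy-1,4-diazatriene, formed in the flask) | C=C(N=C(Cc1ccccc1)C(=NOC)N[C@@H](Cc1ccc(OC(C)(C)C)cc1)C(=O)OC(C)(C)C)c1ccc(OC(C)(C)C)cc1 | intermediate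
16 | tert-butyl N-[3-benzyl-5-(4-tert-butoxyphenyl)-1-methoxy-1,6-dihydropyrazin-2-yl]-O-tert-butyl-L-tyrosinate (formed in the flask) | CON1CC(c2ccc(OC(C)(C)C)cc2)=NC(Cc2ccccc2)=C1N[C@@H](Cc1ccc(OC(C)(C)C)cc1)C(=O)OC(C)(C)C | intermediate
17 | tert-butyl N-[3-benzyl-5-(4-tert-butoxyphenyl)pyrazin-2-yl]-O-tert-butyl-L-tyrosinate | CC(C)(C)OC(=O)[C@H](Cc1ccc(OC(C)(C)C)cc1)Nc1ncc(-c2ccc(OC(C)(C)C)cc2)nc1Cc1ccccc1 | intermediate
18 | N-[3-benzyl-5-(4-hydroxyphenyl)pyrazin-2-yl]-L-tyrosine | OC(=O)[C@H](Cc1ccc(O)cc1)Nc1ncc(-c2ccc(O)cc2)nc1Cc1ccccc1 | intermediate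
19 | (2S)-8-benzyl-2-(4-hydroxybenzyl)-6-(4-hydroxyphenyl)imidazo[1,2-a]pyrazin-3(2H)-one (formed in the flask) | O=C1[C@H](Cc2ccc(O)cc2)N=C2C(Cc3ccccc3)=NC(c3ccc(O)cc3)=CN12 | intermediate
20 | coelenterazine, 8-benzyl-2-(4-hydroxybenzyl)-6-(4-hydroxyphenyl)imidazo[1,2-a]pyrazin-3(7H)-one | O=c1c(Cc2ccc(O)cc2)nc2c(Cc3ccccc3)[nH]c(-c3ccc(O)cc3)cn1-2 | target

Total step count: 10 steps.
Longest linear sequence: 7 steps (steps 1, 2, 3, 4, 8, 9, 10, from phenylacetyl chloride). The phosphazene branch (steps 5, 6, 7) joins at step 8.

Steps most likely to fail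

Step 8 (proposed new method). The phosphazene may be protonated by the acidic benzylic ketone or hydrolysed before it condenses. The diazatriene may also drift into enamine tautomers and decompose faster than it cyclizes. The fallback uses known cross-coupling chemistry, sets out from 5 and comes back to the route at 17. Commercial 3,5-dibromopyrazin-2-amine is benzylated at C3 by Negishi coupling (BnZnBr, PdCl2(PPh3)2, THF) to give 3-benzyl-5-bromopyrazin-2-amine F1. Suzuki coupling with (4-tert-butoxyphenyl)boronic acid (Pd(PPh3)4, K2CO3, dioxane/H2O) should give 3-benzyl-5-(4-tert-butoxyphenyl)pyrazin-2-amine F2. Non-aqueous Sandmeyer bromination (tert-butyl nitrite, CuBr2, MeCN) should give 3-benzyl-2-bromo-5-(4-tert-butoxyphenyl)pyrazine F3. Buchwald–Hartwig N-arylation of the amino ester 6, freed from 5, with F3 (Pd(OAc)2, rac-BINAP, Cs2CO3, toluene, 90 °C) should then give 17; any racemization is immaterial.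

Step 2. Adventitious HCl may protonate the diazo carbon and lead to the chloromethyl ketone, or nitrosation may stray to the benzylic methylene. The fallback sets out from 2 and comes back at 4. Aqueous HBr in Et2O at 0 °C converts diazoketone 2 into 1-bromo-3-phenylpropan-2-one F4. Dimethyl sulfide in acetone gives dimethyl(2-oxo-3-phenylpropyl)sulfonium bromide F5. Treatment with NaNO2 and aqueous HCl in dioxane should nitrosate the sulfonium-activated methylene and exchange dimethyl sulfide for chloride, giving 4.

Step 10. The electron-rich imidazopyrazinone may be oxidized by traces of air during cyclodehydration and isolation, and the activated acid may acylate a phenol of a second molecule. The fallback sets out from 18 and comes back at 20 through an air-stable protected form. Acetic anhydride in pyridine should cyclodehydrate 18 and acetylate both phenols and the C3 enol oxygen, giving 2-(4-acetoxybenzyl)-6-(4-acetoxyphenyl)-8-benzylimidazo[1,2-a]pyrazin-3-yl acetate F6, which can be purified in air. HCl in degassed methanol under argon then removes the three acetyl groups to give 20.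

Further compounds
F1 | step 8 | 3-benzyl-5-bromopyrazin-2-amine | Nc1ncc(Br)nc1Cc1ccccc1
F2 | step 8 | 3-benzyl-5-(4-tert-butoxyphenyl)pyrazin-2-amine | Nc1ncc(-c2ccc(OC(C)(C)C)cc2)nc1Cc1ccccc1
F3 | step 8 | 3-benzyl-2-bromo-5-(4-tert-butoxyphenyl)pyrazine | Brc1ncc(-c2ccc(OC(C)(C)C)cc2)nc1Cc1ccccc1
F4 | step 2 | 1-bromo-3-phenylpropan-2-one | O=C(CBr)Cc1ccccc1
F5 | step 2 | dimethyl(2-oxo-3-phenylpropyl)sulfonium bromide | C[S+](C)CC(=O)Cc1ccccc1.[Br-]
F6 | step 10 | 2-(4-acetoxybenzyl)-6-(4-acetoxyphenyl)-8-benzylimidazo[1,2-a]pyrazin-3-yl acetate | CC(=O)Oc1ccc(Cc2nc3c(Cc4ccccc4)nc(-c4ccc(OC(C)=O)cc4)cn3c2OC(C)=O)cc1
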